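The 2H-pyran ring is disconnected across the C3=C4 double bond and the O1–C8a aryl ether bond, so that an O–CMe2–CH unit is annulated onto an ortho-fluorobenzaldehyde. In one pot, a silyl-protected β-oxy ylide converts the aldehyde into the Z-styrene, and fluoride then frees the tertiary alkoxide, which displaces fluorine at C8a. The step exploits the cis C3=C4 geometry, which holds the C2 oxygen over C8a of the benzene ring, and the aldehyde carbon as C4. The precursor is 5-bromo-2-fluoro-4-methoxybenzaldehyde; its bromine (C6) later carries the side chain, whose (S)-centre comes from asymmetric hydroformylation and whose benzofuran is closed last by Sonogashira coupling and cyclisation.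

Key step: step 4

Remark on numbering: O1, C2, C3, C4, C4a, C5–C8 and C8a are the positions of the 2H-chromene ring of the target.
Assumption: (R,R)-Ph-BPE is taken to give the (R)-aldehyde from the vinylarene, by analogy with styrene; if the sense proves opposite, the (S,S)-ligand is used.

Step 1
Reactants: 1 2-fluoro-4-methoxybenzaldehyde
Product: 2 5-bromo-2-fluoro-4-methoxybenzaldehyde
Conditions: NBS, CF3CO2H, H2SO4 (cat.), rt
Reagents that add atoms: N-bromosuccinimide, O=C1CCC(=O)N1Br
Why: Electrophilic aromatic bromination should go to C5, ortho to the methoxy group and para to fluorine, because the other activated position (C3) is flanked by fluorine and methoxy.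

Step 2
Reactants: 3 methyltriphenylphosphonium bromide
Product: 6 (2-hydroxy-2-methylpropyl)triphenylphosphonium bromide, via methylenetriphenylphosphorane 4 (not isolated), via lithium betaine 5 (not isolated)
Conditions: n-BuLi, THF, 0 °C; acetone, −78 °C; HBr in Et2O, −78 °C to rt
Reagents that add atoms: acetone, CC(C)=O; hydrogen bromide, Br
Why: Addition of the ylide to acetone gives the lithium bromide-stabilised betaine, which is protonated cold before it can collapse to the alkene (interrupted Wittig reaction, the usual entry to β-hydroxyalkylphosphonium salts).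

Step 3
Reactants: 6 (2-hydroxy-2-methylpropyl)triphenylphosphonium bromide
Product: 7 [2-methyl-2-(trimethylsilyloxy)propyl]triphenylphosphonium bromide
Conditions: N,O-bis(trimethylsilyl)acetamide, MeCN, 40 °C
Reagents that add atoms: N,O-bis(trimethylsilyl)acetamide, CC(=N[Si](C)(C)C)O[Si](C)(C)C
Why: Neutral O-silylation of the tertiary alcohol masks the oxygen without any base, so the betaine that would fragment to isobutene and Ph3PO is never formed.

Step 4
Reactants: 7 [2-methyl-2-(trimethylsilyloxy)propyl]triphenylphosphonium bromide; 2 5-bromo-2-fluoro-4-methoxybenzaldehyde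
Product: 11 6-bromo-7-methoxy-2,2-dimethyl-2H-chromene, via siloxy ylide 8 (not isolated), via Z-styrene silyl ether 9 (not isolated), via cesium alkoxide 10 (not isolated)
Conditions: KN(SiMe3)2, THF, −78 °C; add 2, −78 to 0 °C; then THF replaced by DMF, CsF, 18-crown-6, 90 °C
Reagents that add atoms: none
Why: KN(SiMe3)2 converts 7 into the lithium-free, non-stabilised ylide 8, which adds to the aldehyde of 2 through the kinetically favoured cis-oxaphosphetane and collapses to the Z-styrene 9 (Wittig olefination, forming C3=C4; β-oxygenated ylides such as the dioxolanylmethyl ylide are established reagents of this kind). Fluoride then removes the trimethylsilyl group, and the tertiary alkoxide 10, held over the ring by the cis double bond and the gem-dimethyl group, attacks the fluorine-bearing carbon and expels fluoride, an intramolecular SNAr etherification of the type used to make chromans from 3-(2-fluorophenyl)propanols. This closes the pyran ring as a 6-exo-trig addition–elimination and forms O1–C8a. No stereocentre is created; the step needs the Z geometry, which the salt-free conditions and the ortho-fluorine of the aldehyde should favour, and any E-isomer cannot reach C8a and is removed as the open alcohol. Fluorine is displaced in preference to the bromine para to it because it is the better leaving group in addition–elimination and the only halogen within reach of the tether; an elimination–addition path through the aryne next to the methoxy group would place the oxygen on the same carbon. The fluoride set free re-enters the desilylation, so the ring closure sustains itself.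

Step 5
Reactants: 11 6-bromo-7-methoxy-2,2-dimethyl-2H-chromene
Product: 12 6-ethenyl-7-methoxy-2,2-dimethyl-2H-chromene
Conditions: vinylboronic acid pinacol ester, PdCl2(dppf) (cat.), K2CO3, dioxane/H2O, 85 °C
Reagents that add atoms: 4,4,5,5-tetramethyl-2-vinyl-1,3,2-dioxaborolane, C=CB1OC(C)(C)C(C)(C)O1
Why: Suzuki–Miyaura coupling of the aryl bromide installs the vinyl group, and the chromene double bond and the ethers are inert to it.

Step 6
Reactants: 12 6-ethenyl-7-methoxy-2,2-dimethyl-2H-chromene
Product: 14 (S,E)-4-(7-methoxy-2,2-dimethyl-2H-chromen-6-yl)-2-methylpent-2-enal, via (R)-2-arylpropanal 13 (not isolated)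
Conditions: Rh(acac)(CO)2 (cat.), (R,R)-Ph-BPE, CO/H2 (1:1, 10 bar), toluene, 60 °C; then Ph3P=C(Me)CHO, 50 °C
Reagents that add atoms: carbon monoxide, [C-]#[O+]; 2-(triphenylphosphoranylidene)propanal, CC(C=O)=P(c1ccccc1)(c1ccccc1)c1ccccc1
Why: Branch-selective asymmetric hydroformylation of the vinylarene sets the benzylic centre by enantioface-selective rhodium hydride insertion under control of the chiral bisphospholane, and the configurationally labile aldehyde is trapped in the same pot by Wittig olefination with the stabilised ylide, which should give the E-enal while the hindered ring alkene stays untouched.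

Step 7
Reactants: 14 (S,E)-4-(7-methoxy-2,2-dimethyl-2H-chromen-6-yl)-2-methylpent-2-enal
Product: 15 (S,E)-7-methoxy-2,2-dimethyl-6-(4-methylhex-3-en-5-yn-2-yl)-2H-chromene
Conditions: Me3SiCHN2, LiN(i-Pr)2, THF, −78 °C; then 14, −78 to 0 °C
Reagents that add atoms: (trimethylsilyl)diazomethane, C[Si](C)(C)C=[N+]=[N-]
Why: Colvin homologation (addition of the lithiated diazomethane, Peterson-type loss of silanolate, loss of N2 and 1,2-hydrogen shift of the alkylidene carbene) should give the terminal enyne, with carbonyl addition at −78 °C outrunning γ-deprotonation so that the (S)-centre and the E-alkene are kept.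

Step 8
Reactants: 16 1-(2,4-dihydroxyphenyl)ethanone
Product: 17 1-(2,4-dihydroxy-5-iodophenyl)ethanone
Conditions: ICl, AcOH, rt
Reagents that add atoms: iodine monochloride, ClI
Why: Electrophilic aromatic iodination should favour C5, para to the chelated 2-hydroxyl and ortho to the 4-hydroxyl, over the more crowded C3 between the two hydroxyls.

Step 9
Reactants: 15 (S,E)-7-methoxy-2,2-dimethyl-6-(4-methylhex-3-en-5-yn-2-yl)-2H-chromene; 17 1-(2,4-dihydroxy-5-iodophenyl)ethanone
Product: 19 1-{6-hydroxy-2-[(2E,4S)-4-(7-methoxy-2,2-dimethyl-2H-chromen-6-yl)pent-2-en-2-yl]-1-benzofuran-5-yl}ethanone (CNP0347774.1), via ortho-alkynylphenol 18 (not isolated)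
Conditions: PdCl2(PPh3)2 (cat.), CuI (cat.), Et3N, DMF, 60 °C
Reagents that add atoms: none
Why: Sonogashira coupling followed by 5-endo-dig addition of the only ortho hydroxyl to the alkyne (one-pot benzofuran annulation) gives the 5-acetyl-6-hydroxybenzofuran, and the amine base is too weak to touch the allylic, benzylic C–H, so the (S)-centre and the E-alkene persist.

Compound list
1 | 2-fluoro-4-methoxybenzaldehyde | COc1ccc(C=O)c(F)c1 | starting material
2 | 5-bromo-2-fluoro-4-methoxybenzaldehyde | COc1cc(F)c(C=O)cc1Br | intermediate
3 | methyltriphenylphosphonium bromide | C[P+](c1ccccc1)(c1ccccc1)c1ccccc1.[Br-] | starting material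
4 | methylenetriphenylphosphorane | C=P(c1ccccc1)(c1ccccc1)c1ccccc1 | intermediate
5 | lithium bromide adduct of the betaine 2-methyl-1-(triphenylphosphonio)propan-2-olate | CC(C)([O-])C[P+](c1ccccc1)(c1ccccc1)c1ccccc1.[Li+].[Br-] | intermediate
6 | (2-hydroxy-2-methylpropyl)triphenylphosphonium bromide | CC(C)(O)C[P+](c1ccccc1)(c1ccccc1)c1ccccc1.[Br-] | intermediate
7 | [2-methyl-2-(trimethylsilyloxy)propyl]triphenylphosphonium bromide | CC(C)(C[P+](c1ccccc1)(c1ccccc1)c1ccccc1)O[Si](C)(C)C.[Br-] | intermediate
8 | [2-methyl-2-(trimethylsilyloxy)propylidene]triphenylphosphorane | CC(C)(C=P(c1ccccc1)(c1ccccc1)c1ccccc1)O[Si](C)(C)C | intermediate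
9 | (Z)-{[4-(5-bromo-2-fluoro-4-methoxyphenyl)-2-methylbut-3-en-2-yl]oxy}trimethylsilane | COc1cc(F)c(/C=C\C(C)(C)O[Si](C)(C)C)cc1Br | intermediate
10 | cesium (Z)-4-(5-bromo-2-fluoro-4-methoxyphenyl)-2-methylbut-3-en-2-olate | COc1cc(F)c(/C=C\C(C)(C)[O-])cc1Br.[Cs+] | intermediate
11 | 6-bromo-7-methoxy-2,2-dimethyl-2H-chromene | COc1cc2c(cc1Br)C=CC(C)(C)O2 | intermediate
12 | 6-ethenyl-7-methoxy-2,2-dimethyl-2H-chromene | COc1cc2c(cc1C=C)C=CC(C)(C)O2 | intermediate
13 | (R)-2-(7-methoxy-2,2-dimethyl-2H-chromen-6-yl)propanal | COc1cc2c(cc1[C@@H](C)C=O)C=CC(C)(C)O2 | intermediate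
14 | (S,E)-4-(7-methoxy-2,2-dimethyl-2H-chromen-6-yl)-2-methylpent-2-enal | COc1cc2c(cc1[C@@H](C)/C=C(\C)C=O)C=CC(C)(C)O2 | intermediate
15 | (S,E)-7-methoxy-2,2-dimethyl-6-(4-methylhex-3-en-5-yn-2-yl)-2H-chromene | COc1cc2c(cc1[C@@H](C)/C=C(\C)C#C)C=CC(C)(C)O2 | intermediate
16 | 1-(2,4-dihydroxyphenyl)ethanone | CC(=O)c1ccc(O)cc1O | starting material
17 | 1-(2,4-dihydroxy-5-iodophenyl)ethanone | CC(=O)c1cc(I)c(O)cc1O | intermediate
18 | 1-{2,4-dihydroxy-5-[(3E,5S)-5-(7-methoxy-2,2-dimethyl-2H-chromen-6-yl)-3-methylhex-3-en-1-yn-1-yl]phenyl}ethanone | COc1cc2c(cc1[C@@H](C)/C=C(\C)C#Cc1cc(C(C)=O)c(O)cc1O)C=CC(C)(C)O2 | intermediate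
19 | 1-{6-hydroxy-2-[(2E,4S)-4-(7-methoxy-2,2-dimethyl-2H-chromen-6-yl)pent-2-en-2-yl]-1-benzofuran-5-yl}ethanone | COc1cc2c(cc1[C@@H](C)/C=C(\C)c1cc3cc(C(C)=O)c(O)cc3o1)C=CC(C)(C)O2 | target

Total step count: 9. Longest linear sequence: 7 steps (steps 2, 3, 4, 5, 6, 7 and 9).

Steps most likely to fail

Step 4. The olefination with the hindered ylide may lose Z-selectivity, and the displacement of fluoride may be slow once the activating aldehyde has been consumed. The fallback sets out from 2 and comes back at 11, making the same two bonds in separate operations. The fluorine of 2 is displaced first, while the aldehyde still activates it, by the potassium alkoxide of 2-methylbut-3-en-2-ol (KH, THF, 0 °C to rt) to give 5-bromo-4-methoxy-2-[(2-methylbut-3-en-2-yl)oxy]benzaldehyde F1. Wittig methylenation (Ph3P=CH2, THF) gives 1-bromo-5-ethenyl-2-methoxy-4-[(2-methylbut-3-en-2-yl)oxy]benzene F2. Ring-closing metathesis with the second-generation Grubbs catalyst (CH2Cl2, 40 °C) then closes C3=C4 with loss of ethene and returns to 11; the ring enforces the cis geometry.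

Step 6. The hydroformylation of the ortho-methoxy vinylarene may show insufficient enantioface or branched/linear control. The fallback sets out from 11 and comes back at 13, taking the stereocentre from the chiral pool. Bromide 11 is converted into (7-methoxy-2,2-dimethyl-2H-chromen-6-yl)magnesium bromide F3 (Mg, LiCl, THF). F3 displaces the triflate of ethyl (R)-2-(trifluoromethylsulfonyloxy)propanoate, made from ethyl (R)-lactate (ZnCl2 cat., THF, 0 °C), by SN2 with inversion at carbon. This should give ethyl (R)-2-(7-methoxy-2,2-dimethyl-2H-chromen-6-yl)propanoate F4; the descriptor stays R because the priority order changes. Reduction with i-Bu2AlH (CH2Cl2, −78 °C) gives aldehyde 13, which is treated at once with the ylide of step 6.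

Step 7. The basic lithiated diazomethane may deprotonate the enal at the γ-position instead of adding to the carbonyl, which would racemise the benzylic centre or deconjugate the alkene. The fallback sets out from 14 and comes back at 15 by a Corey–Fuchs sequence that never exposes the enal to a base. Neutral dibromo-olefination (CBr4, PPh3, CH2Cl2, 0 °C) gives (S,E)-6-(6,6-dibromo-4-methylhexa-3,5-dien-2-yl)-7-methoxy-2,2-dimethyl-2H-chromene F5. Bromine–lithium exchange and rearrangement (n-BuLi, THF, −78 °C), where exchange is faster than any C–H deprotonation, followed by aqueous quench gives 15.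

Further compounds
F1 | step 4 | 5-bromo-4-methoxy-2-[(2-methylbut-3-en-2-yl)oxy]benzaldehyde | COc1cc(OC(C)(C)C=C)c(C=O)cc1Br
F2 | step 4 | 1-bromo-5-ethenyl-2-methoxy-4-[(2-methylbut-3-en-2-yl)oxy]benzene | COc1cc(OC(C)(C)C=C)c(C=C)cc1Br
F3 | step 6 | (7-methoxy-2,2-dimethyl-2H-chromen-6-yl)magnesium bromide | COc1cc2c(cc1[Mg]Br)C=CC(C)(C)O2
F4 | step 6 | ethyl (R)-2-(7-methoxy-2,2-dimethyl-2H-chromen-6-yl)propanoate | COc1cc2c(cc1[C@@H](C)C(=O)OCC)C=CC(C)(C)O2
F5 | step 7 | (S,E)-6-(6,6-dibromo-4-methylhexa-3,5-dien-2-yl)-7-methoxy-2,2-dimethyl-2H-chromene | COc1cc2c(cc1[C@@H](C)/C=C(\C)C=C(Br)Br)C=CC(C)(C)O2
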